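Readings and results were generated by integration from invented constants; the scatter is artificial.

At 5.0 min the flask, which is the violet run followed further, lies beyond its last reading at 60.0 s, so the reckoning needs a quantity from which time has dropped out.

| flask | starting material | partner | capture agent | protic impurity | free catalyst | remark | time |
|---|---|---|---|---|---|---|---|
| violet | 1 mM | 1 mM | 0.10 mM | 0.30 mM | 5 µM | the very flask that is asked about, followed so far |  |
| green | 1.5 mM | 1 mM | 0.10 mM | 0.30 mM | 5 µM | run made earlier |  |
| flask | 1.0 mM | 1.00 mM | 0.100 mM | 0.300 mM | 5.0 µM |  | 5.0 min |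

| run | time / s | target / % | catalyst intermediate D / % | starting material / % | catalyst intermediate C / % |
|---|---|---|---|---|---|
| violet | 10.0 | 3 | 1 | 98 | 0 |
| violet | 15.0 | 2 | 0 | 94 | 1 |
| violet | 25.0 | 4 | 0 | 92 | 0 |
| violet | 30.0 | 5 | 1 | 91 | 0 |
| violet | 40.0 | 7 | 1 | 90 | 0 |
| violet | 50.0 | 4 | 1 | 88 | 0 |
| violet | 60.0 | 11 | 1 | 83 | 0 |
| green | 10.0 | 0 | 0 | 96 | 1 |
| green | 15.0 | 0 | 0 | 97 | 0 |
| green | 20.0 | 2 | 0 | 96 | 2 |
| green | 30.0 | 2 | 0 | 93 | 3 |
| green | 50.0 | 6 | 0 | 91 | 2 |
| green | 80.0 | 4 | 0 | 86 | 0 |
| green | 120 | 7 | 0 | 82 | 1 |

(readings scatter by 1.5 percentage points)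

- the species that holds most of what was charged as starting material, at 5.0 min (target / catalyst intermediate C / starting material / catalyst intermediate D)
- the largest share itself, whichever of these holds it, in percent of the starting material charged

The last rows of the two target columns come first. Green at 120 s holds c(target) = 0.105 mM, and violet at 60.0 s holds 0.110 mM. These are about the same, although green ran twice as long on a richer charge. Each reading carries a scatter of 1.5 percentage points, but the pair suggests a catalyst that makes a limited amount of target. One exit from the round stands in the scheme: catalyst intermediate A meets capture agent.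

Dividing the rate of target formation by the rate of catalyst capture removes time and leaves the capacity N, the target made per catalyst charged before capture, a turnover number. Green reads N = 21.0.

For the flask, N times c(free catalyst) gives target of 10.5%. The protic impurity can remove 30.0%, one for one, and the catalyst forms can hold 0.500%. Counting the full 30.0% as quenched and the 0.500% as held in catalyst forms, this estimate leaves starting material 59.0%, more than the target, so this reckoning names starting material, at about that share.

The forecast names starting material at 65%, within 55% to 74%, and differs from this reckoning on the target: “Target is probably about 20%, or about 30% if the catalyst survives”.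

    partner + free catalyst ⇌ catalyst intermediate A (K = 800 M⁻¹, k = 7100 M⁻¹ s⁻¹)
    catalyst intermediate A → catalyst intermediate B (k = 3.80 s⁻¹)
    starting material + catalyst intermediate B ⇌ catalyst intermediate C (K = 170 M⁻¹, k = 7300 M⁻¹ s⁻¹)
    catalyst intermediate C → catalyst intermediate D (k = 5.30 s⁻¹)
    catalyst intermediate D ⇌ free catalyst + target (K = 0.00120 M, k = 7.40 s⁻¹)
    catalyst intermediate A + capture agent → trapped intermediate (k = 1400 M⁻¹ s⁻¹)
    starting material + protic impurity → quenched substrate (k = 4.50 M⁻¹ s⁻¹)

The flask gives starting material at 67.0%. Trapped intermediate then holds 97.7% of the catalyst, and target stands at 13.6%. This flask's own capacity is therefore 27.2, above the 21.0 read from green. Applied to the neighbour charged with 0.020 mM of free catalyst, that capacity gives target of 54.4%, and that neighbour holds 53.7% of target against 31.5% of starting material.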